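A small charge of racemic substrate, Z and E side by side, meets solid G, which feeds dissolved J. J turns Z into J.Z and E into J.E, while Z and E also interconvert through D, which drains to Q: a dynamic kinetic resolution with a leak.

all flasks: Z 0.050 M; G 2.20 equiv; E 0.050 M; time 12 h
- ash: temperature 5 °C
- birch: temperature 25 °C
- larch: temperature −15 °C

- the flask that comes out highest in share of J.Z in all that became J.Z or J.E or Q, or "all alike" when all lie within 1.5 percentage points (ash / birch / larch / all alike)
- share of J.Z in all that became J.Z or J.E or Q, ash
- share of J.Z in all that became J.Z or J.E or Q, birch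
- share of J.Z in all that became J.Z or J.E or Q, larch

- J is single-handed; Z and E are mirror images of each other, charged as a racemate, each of them at the stated concentration
- solid, in amounts per volume of the solution: G
- at 5 °C the constants are as listed, elsewhere as the activation energies and enthalpies make them
- at the start none of G is in solution
- the handed part of J does not stay in what it makes, so the products of the two hands are mirror images too

    J + Z → J.Z (k1 = 0.073 M⁻¹ min⁻¹, Ea1 = 47.0 kJ mol⁻¹)
    Z ⇌ D (K2 = 0.49, k2 = 0.0052 min⁻¹, Ea2 = 82.0 kJ mol⁻¹, ΔH2 = −12.0 kJ mol⁻¹)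
    J + E → J.E (k3 = 0.027 M⁻¹ min⁻¹, Ea3 = 76.0 kJ mol⁻¹)
    E ⇌ D (K2 = 0.49, k2 = 0.0052 min⁻¹, Ea2 = 82.0 kJ mol⁻¹, ΔH2 = −12.0 kJ mol⁻¹)
    D → Q (k5 = 0.0022 min⁻¹, Ea5 = 93.0 kJ mol⁻¹)
    G ⇌ J, rate k6*(cs6 - [J]) while solid is left; crystals form when [J] > cs6 (cs6 = 20 mM, k6 = 0.0045 min⁻¹)
    (constants at 5 °C)

I divide one rate by another so that time drops out. Suppose D stands in equilibrium with Z and E, so that c(D) = K·c(Z) and c(E) = c(Z). Then J.Z forms at kZ·c(J)·c(Z), J.E at kE·c(J)·c(Z) and Q at kQ·K·c(Z), and c(Z) cancels. At 5 °C, kZ is 0.073 M⁻¹ min⁻¹, kE 0.027 M⁻¹ min⁻¹, kQ 0.0022 min⁻¹ and K 0.49. With c(J) at its solubility cs, 20 mM, I get S = kZ·cs/(kZ·cs + kE·cs + kQ·K), which for ash is 47.4%. I call S the saturated share, the fraction of each moment's product that is J.Z when J is saturated. Carried by the activation energies and the enthalpy, it becomes 26.1% for birch and 72.7% for larch, so I commit to larch as the highest.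

Is one number enough? J starts from nothing and fills with a half-life of 2.57 h. In birch the leak by itself halves the pool of Z, E and D in 2.40 h, less than that, so I expect birch well below its S. In larch, D exchanges with Z and E together, and by this exchange it relaxes with a half-life of 9.29 h, shorter than the 12 h allowed, but only by a factor of 1.29. So I expect D to lag for a good part of the larch run and Q to come late, and larch may stand above its S.

The forecast names larch, with 36% (31% to 41%) for ash, 12% (9% to 16%) for birch and 79% (74% to 83%) for larch. For birch it says “slow dissolution of G limits J, so most material drains through D to Q”. Its figures differ from my S, lower for ash and birch and higher for larch.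

The flasks give 35.1% for ash, 10.5% for birch and 79.7% for larch, so larch is highest, and each value lies inside the forecast's range.

Larch has converted 22.1% at the end. Left 120 h, larch reads 67.5%, below its S of 72.7%.

For a repeat of birch at 0 °C, S comes to 53.8%. That flask gives 44.3%, below its S, as ash stands below 47.4%.

The numbers were chosen freely, and the outcome is calculated.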